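A chain length reckoned from the charge of X looks like a forecast but is a floor, and two chemists argue over how far above it this flask stands.

common to all: L 2.2 M (fed, over 30 s); X 0.4 mol%
- dawn: J 1.8 mM; the very flask that is asked about, followed so far; the fed solution adds 0.50 times the starting volume
- summer: J 0.90 mM; run made earlier; the fed solution adds 0.50 times the starting volume
- flask: J 1.8 mM; the fed solution adds 0.50 times the starting volume; time 10 min

- dawn (time / s: Z / %, L / %): 15.0: 0.6, 51.0; 30.0: 2.2, 100.5; 50.0: 0.5, 100.8; 60.0: 1.1, 101.3; 80.0: 0.7, 98.8; 90.0: 0.9, 102.2; 120: 1.0, 100.5
- summer (time / min: Z / %, L / %): 0.500: 0, 100.6; 1.00: 0, 98.4; 1.50: 1.2, 98.7; 2.50: 3.1, 96.8; 3.00: 6.5, 95.0; 4.00: 14.5, 87.6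

(standard deviation of a reading: 1 percentage point)

- amounts are per litre of the starting volume; all of the dose is in the solution fed
- the average divides the monomer in chains by the number of chains begun, living and dead together
- steps that have been proposed: L + G -> E + Z; L + E -> Z + E; X -> G; G + J -> Q
- the earlier runs do not show the number of chains; that part of a forecast is a guess
- percentages count the whole charge, also what has not yet gone in

- average number of monomer units in a chain (chains begun, living or dead) at 10 min
- part of the L that has reacted at 10 min

Both start from the turnover count, the L charged per X charged (the monomer-to-initiator ratio), 250. If each chain begun costs one X, the average chain equals this count, times the part of L reacted, divided by the share of the X charge that has begun chains.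

The first chemist reads the runs, with Z in the dawn run near the scatter up to 2 min, as X releasing G slowly while J takes the first of it. After that, she says, G starts chains promptly. Her forecast is 300 units and 55% reacted, “assuming fast initiation”. By the count, those two numbers mean a share of 45.8%.

The second chemist objects that Z reaching 14.5% at 4.00 min in the summer run shows how fast L goes, and that is the number of chains times the speed of each. Few quick chains and many slow ones can draw the same curve, so the share is a guess. His own reckoning gives not a forecast but a floor of 138 units at her conversion, and he bets that G waits and the share is smaller.

At 10 min this flask gives chains of 2820 units with 70.9% of the L reacted, so the count puts the share at 6.30%, below hers. Her prompt starts belong to a G whose half-life is short against that of X. Here the half-life of G, by its chain-starting step alone with the other charges taken as all present, is 19 min, against 3.0 min for X turning into G alone.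

    L + G → E + Z (k = 2.81 × 10⁻⁴ M⁻¹ s⁻¹)
    L + E → Z + E, rate k2*[E]*[L] (k = 13.0 M⁻¹ s⁻¹)
    X → G (k = 0.00387 s⁻¹)
    G + J → Q (k = 783 M⁻¹ s⁻¹)

A second flask, the same but with 0.0011 M of J, keeps the count at 250. With its 76.8% reacted and the first flask's share, the count gives 3048 units. The computed chain is 2790, a share of 6.88%.

The data are calculated for an exercise; noise was put on by code.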